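## Structural features

The target is a monocyclic 1,2-dioxolane (O1–O2–C3–C4–C5, carboxyl carbon = C1) whose two oxygen-bearing ring carbons are both fully substituted. C3 carries a methyl group and the CH2CO2H arm (C2–C1); C5 carries a methyl group and a chain that starts at C6. The chain has a methyl-branched stereocentre at C7, six methylenes (C8–C13) and an (E,E)-diene C14=C15–C16=C17 conjugated to a phenyl ring. No two stereocentres are directly bonded: C3 (S) and C5 (R) are 1,3-related across the ring methylene C4, with the acid arm and the C6 chain on opposite faces, and C7 (R) is 1,3-related to C5 across C6. The fragile groups are the O–O bond (phosphines, hydrides, low-valent metals, hydrogenation), the β-peroxy carbonyl array C1–C2–C3–O2 (ring opening by strong base) and the electron-rich styryl diene (ozone, Lewis acids, carbocations). The real difficulty is to build two tetrasubstituted C–O centres joined by a peroxide in the correct relative and absolute sense when the only existing stereocentre, C7, is remote, and to introduce the diene only after all oxidising and cationic steps. The key step uses the fact that C5 is at the ketone oxidation level while C4, C3, the C3 methyl and the arm form the isobutenyl unit of a 3-methylbut-3-enoate. A C5 peroxycarbenium ion and that alkene can therefore form C4–C5 and C3–O2 in one operation. C5–C10 with the C7 methyl is the carbon skeleton of (R)-citronellal.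

## Logic of the disconnections

25 ⇒ 24. The C1–OH bond is traced back to a C1–OMe bond. The acid must be masked through the Lewis-acid and carbanion steps, and the gain is a neutral, chromatographable series of intermediates. The forward step must hydrolyse the ester without triggering β-elimination of O2 from C3 and without acid damage to the diene.

24 ⇒ 21 + 22. The C14=C15 bond is cut. The diene is the most oxidisable and most nucleophilic part of the molecule and cannot be present during ozonolysis or cation chemistry, so it is added last. The chain is reduced to a saturated aldehyde and the styryl unit comes from a commercial phosphonate. The forward step must be E-selective and must use a carbanion that neither reduces the O–O bond nor deprotonates C2.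

21 ⇒ 20 ⇒ 19. These are functional-group changes at C14 only (C14=O back to C14–OH back to C14–OSi). A bulky silyl ether is the form of C14 that survives ozone, silyl triflate and SnCl4. The forward steps need non-basic desilylation and a non-reducing oxidation.

19 ⇒ 15 + 16. The C4–C5 and C3–O2 bonds are cut; this is the strategic disconnection. It removes the ring and both quaternary stereocentres at once and gives two partners of similar size, one of them commercial. The forward step must ionise the ketal cleanly, must win against fragmentation of the cation, and leaves a diastereomer separation.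

15 ⇒ 14 ⇒ 12. The O–Si bond is removed, then the C5(OMe)(OOH) pair is traced back to a C5=CH2 alkene. Ozonolysis in methanol puts the peroxide on C5 at the ketone oxidation level without concentrated hydrogen peroxide. The forward step requires the primary ozonide to fragment towards the more substituted carbonyl oxide and the silyl ether to survive ozone.

12 ⇒ 11. The C5=CH2 bond is traced back to C5=O. The gain is a simple methyl ketone. The forward methylenation is safe because C7 is β to the carbonyl and cannot epimerise.

11 ⇒ 10 ⇒ 8 + 3. The C10–C11 bond is cut, through the C10=C11 alkene. This joins the terpene-derived C5–C10 unit to a four-carbon piece (C11–C14) that already carries the protected oxygen. The forward Wittig reaction must take the aldehyde in preference to the methyl ketone, and hydrogenation must come before any alkene or peroxide that is to be kept.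

8 ⇒ 6 ⇒ 5 ⇒ 4. The C10 aldehyde is traced back to the C10=C(CH3)2 alkene, and the C5–CH3 bond is cut back to the aldehyde of 4. C7 comes from the chiral pool with the correct configuration and is never α to a carbonyl. The forward steps are a Grignard addition, an oxidation and an ozonolysis that leaves the ketone untouched.

3 ⇒ 2 ⇒ 1. The C–P bond and the O–Si bond are cut back to a commercial bromo alcohol. The forward silylation must be faster than cyclisation of the bromo alcohol.

## Other disconnections considered

Alternative 1: The cut goes through both ring C–O bonds (C3–O2 and C5–O1). The two oxygens come from O2 and the carbons from vinylcyclopropane A2, whose C3–C5 bond is broken. In the forward step, phenylselenyl radical (PhSeSePh, light) adds to the vinyl terminus of A2 and the cyclopropylcarbinyl radical opens to the tertiary C5 radical. O2 is taken up, the peroxyl radical closes 5-exo onto C3, and loss of the selenyl radical restores the vinyl group in A1.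
- In its favour: the peroxide is created from O2 in the ring-forming event itself. No hydroperoxide or ozonide has to be prepared and handled beforehand and no Lewis acid is needed. On the safety of the peroxide-forming stage this alternative is the better plan.
- Against it: A1 has a vinyl group where the target needs CH2CO2H. An anti-Markovnikov hydration and two-stage oxidation of a hindered alkene next to an O–O bond would have to follow, and boranes are not innocent towards peroxides. A2 is a tetrasubstituted cyclopropane that needs several steps of its own, and its ring stereochemistry is lost on opening.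
- Comparison: on stereocontrol the two plans are equal. In both, C5 passes through a planar intermediate (radical there, cation here) that C7 cannot bias, and the closure onto C3 distinguishes only a methyl from a primary carbon substituent. On step economy the chosen plan is clearly shorter, because the arm arrives with the right carbon count and oxidation level.

Alternative 2: Only the C5–O1 bond is cut. In precursor A4, C3 already carries the peroxide as a triethylsilyl peroxide and C5 is a 1,1-disubstituted alkene carbon whose methylene becomes the C5 methyl. In the forward step a cobalt hydride, formed from the divalent cobalt complex Co(salen), the N-fluoropyridinium oxidant and PhSiH3, transfers a hydrogen atom to the methylene. The tertiary C5 radical is oxidised through an alkylcobalt species to a cation equivalent, and the silylperoxy oxygen on C3 closes the ring with loss of silicon to give A3.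
- In its favour: C3 is fixed beforehand in absolute terms by a Sharpless asymmetric epoxidation and stereospecific conversion into the tertiary peroxide. At most two diastereomers (the C5 epimers) can then form, both with the correct C3. On stereochemical control this alternative is better than the chosen plan. The closure also forms a single bond under nearly neutral conditions.
- Against it: A4 needs a long sequence (asymmetric epoxidation, reductive epoxide opening, activation, perhydrolysis with inversion at a tertiary carbon, double silylation). Capture of a radical–polar crossover intermediate by a peroxy oxygen is far less documented than capture by alcohols. Low-valent cobalt and a silane can attack O–O bonds. After ring closure the arm must still be taken from CH2CH2OSiEt3 to CH2CO2H in the presence of the second silyl ether.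
- Comparison: C5 is still not controlled by C7, so the plans are equal on that point. The chosen key step rests on the better-established reaction type and the chosen route is markedly shorter.

Alternative 3: The cuts are C3–C4 and C5–O1, so the roles of the partners are exchanged. The peroxycarbenium ion sits on C3 and comes from the small ketal A6; the alkene is the chain-bearing 2-methylalk-1-ene, which is compound 12 of the chosen route. In the forward step SnCl4 ionises A6, the CH2 carbon of 12 bonds to C3, and the tertiary C5 cation is captured by the silylperoxy oxygen to give A5.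
- In its favour: 12 is a plain 1,1-dialkyl alkene with no electron-withdrawing group and should be a better nucleophile than 16. On reactivity in the annulation this alternative is the better one. The ozonolysis and silylation are also done on a cheap four-carbon fragment, which saves steps 9 and 10 on the main line.
- Against it: the arm arrives as CH2CH2OAc, one oxidation level too low. Deacetylation, oxidation to the acid and esterification add about three steps, which must be orthogonal to the C14 silyl ether. Such annulations work best with excess alkene, but here the alkene is the valuable partner. The acetate carbonyl can also engage the C3 cation in a six-membered acyloxonium ion.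
- Comparison: the stereochemical problem is identical (equal). The overall count comes out about one step longer than the chosen plan.

Key step: step 11

Remark on the structures: precursor 15 and product 19 were checked atom by atom against the target and need no structural change; (R)-citronellal supplies C7 in the required sense, and the target is (3S,5R,7R). The one correction concerns step 11: since neither the face of C5 nor the cis/trans outcome of the closure is strongly biased, three ring diastereomers (not one epimer) must be expected beside 19.

Assumption: the four ring diastereomers from step 11 can be separated on silica (preparative HPLC if needed) at the stage of 19 or, failing that, of 20. The relative configuration across the ring would be assigned by NOE and the relation to C7 by a crystalline derivative or comparison of 25 with the natural acid. All peroxide-containing materials (from step 9 on) are handled on small scale, cold, behind a shield and never concentrated to dryness with heating.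

## Steps

Step 1
Reactants: 1 4-bromobutan-1-ol
Product: 2 (4-bromobutoxy)tri(propan-2-yl)silane
Conditions: iPr3SiCl, imidazole, CH2Cl2, 0 °C → rt
Reagents that add atoms: chlorotri(propan-2-yl)silane, CC(C)[Si](Cl)(C(C)C)C(C)C
Why: Silylation of a primary alcohol with a silyl chloride and imidazole; run cold so that silylation outruns cyclisation of the bromo alcohol to tetrahydrofuran.

Step 2
Reactants: 2 (4-bromobutoxy)tri(propan-2-yl)silane
Product: 3 triphenyl{4-[tri(propan-2-yl)silyloxy]butyl}phosphonium bromide
Conditions: PPh3, MeCN, 80 °C
Reagents that add atoms: triphenylphosphine, c1ccc(cc1)P(c1ccccc1)c1ccccc1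
Why: SN2 quaternisation of triphenylphosphine by a primary bromide; the bulky silyl ether tolerates the neutral, hot conditions.

Step 3
Reactants: 4 (R)-citronellal [(3R)-3,7-dimethyloct-6-enal]
Product: 5 (4R)-4,8-dimethylnon-7-en-2-ol (both C2 epimers)
Conditions: MeMgBr, Et2O, 0 °C; aq. NH4Cl
Reagents that add atoms: methylmagnesium bromide, C[Mg]Br
Why: Grignard addition to the aldehyde installs the future C5 methyl; the new carbinol centre forms without control, which does not matter because it is oxidised in step 4.

Step 4
Reactants: 5 (4R)-4,8-dimethylnon-7-en-2-ol
Product: 6 (4R)-4,8-dimethylnon-7-en-2-one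
Conditions: Dess–Martin periodinane, CH2Cl2, 0 °C → rt
Reagents that add atoms: none
Why: Dess–Martin oxidation of a secondary alcohol; the trisubstituted alkene is untouched and the methyl-bearing stereocentre is β to the new carbonyl, so it cannot epimerise.

Step 5
Reactants: 6 (4R)-4,8-dimethylnon-7-en-2-one
Product: 8 (4R)-4-methyl-6-oxoheptanal, via secondary ozonide 7 (not isolated)
Conditions: O3, CH2Cl2, −78 °C; then Me2S, −78 °C → rt
Reagents that add atoms: ozone, [O-][O+]=O
Why: Ozonolysis with reductive work-up cleaves the electron-rich trisubstituted alkene while the ketone is inert to ozone; 8 is used crude and promptly so that acid- or base-induced intramolecular aldol reaction is avoided.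

Step 6
Reactants: 3 triphenyl{4-[tri(propan-2-yl)silyloxy]butyl}phosphonium bromide; 8 (4R)-4-methyl-6-oxoheptanal
Product: 10 (4R,7Z)-4-methyl-11-[tri(propan-2-yl)silyloxy]undec-7-en-2-one, via phosphorus ylide 9 (not isolated)
Conditions: 3, NaN(SiMe3)2, THF, 0 °C; then 8, −78 °C → rt
Reagents that add atoms: none
Why: Wittig olefination with a non-stabilised ylide, which takes the aldehyde much faster than the methyl ketone at low temperature when the ylide is not in excess; the Z/E ratio of the new C10=C11 bond is irrelevant because it is hydrogenated next.

Step 7
Reactants: 10 (4R,7Z)-4-methyl-11-[tri(propan-2-yl)silyloxy]undec-7-en-2-one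
Product: 11 (4R)-4-methyl-11-[tri(propan-2-yl)silyloxy]undecan-2-one
Conditions: H2 (1 atm), Pd/C, EtOAc, rt
Reagents that add atoms: none
Why: Heterogeneous hydrogenation of a disubstituted alkene; ketone and silyl ether are inert, and the step is placed before the C5 methylene and the peroxide exist.

Step 8
Reactants: 11 (4R)-4-methyl-11-[tri(propan-2-yl)silyloxy]undecan-2-one
Product: 12 {[(8R)-8,10-dimethylundec-10-en-1-yl]oxy}tri(propan-2-yl)silane
Conditions: Ph3PCH3Br, KOtBu, THF, 0 °C → rt
Reagents that add atoms: methyltriphenylphosphonium bromide, C[P+](c1ccccc1)(c1ccccc1)c1ccccc1.[Br-]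
Why: Wittig methylenation of a methyl ketone; the stereocentre is β to the carbonyl, so the basic ylide cannot epimerise it.

Step 9
Reactants: 12 {[(8R)-8,10-dimethylundec-10-en-1-yl]oxy}tri(propan-2-yl)silane
Product: 14 {[(8R)-10-hydroperoxy-10-methoxy-8-methylundecyl]oxy}tri(propan-2-yl)silane (both C10 epimers), via carbonyl oxide 13 (not isolated)
Conditions: O3, CH2Cl2/MeOH, −78 °C; N2 purge; no reductant
Reagents that add atoms: ozone, [O-][O+]=O; methanol, CO
Why: Ozonolysis of a 1,1-disubstituted alkene in methanol: the primary ozonide fragments to formaldehyde and the more substituted carbonyl oxide 13, which methanol traps as the α-methoxy hydroperoxide. The ketal centre forms as both epimers, which is of no consequence because it becomes planar in step 11; any ketone 11 from the reverse fragmentation can be returned to step 8.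

Step 10
Reactants: 14 {[(8R)-10-hydroperoxy-10-methoxy-8-methylundecyl]oxy}tri(propan-2-yl)silane
Product: 15 triethyl{[(4R)-2-methoxy-4-methyl-11-[tri(propan-2-yl)silyloxy]undecan-2-yl]peroxy}silane (both ketal epimers)
Conditions: Et3SiOTf, Et3N, DMF, 0 °C
Reagents that add atoms: triethylsilyl trifluoromethanesulfonate, CC[Si](CC)(CC)OS(=O)(=O)C(F)(F)F
Why: O-Silylation of a hydroperoxide with a silyl triflate and an amine base; it caps the acidic OOH and gives the silyl peroxyketal class from which peroxycarbenium ions are generated.

Step 11
Reactants: 15 triethyl{[(4R)-2-methoxy-4-methyl-11-[tri(propan-2-yl)silyloxy]undecan-2-yl]peroxy}silane; 16 methyl 3-methylbut-3-enoate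
Product: 19 methyl 2-[(3S,5R)-3,5-dimethyl-5-[(2R)-2-methyl-9-[tri(propan-2-yl)silyloxy]nonyl]-1,2-dioxolan-3-yl]acetate, via peroxycarbenium ion 17 (not isolated), via tertiary C3 carbocation 18 (not isolated)
Conditions: SnCl4, 16 (excess), CH2Cl2, −78 °C; aq. NaHCO3
Reagents that add atoms: none
Why: SnCl4 removes the methoxy group of 15 (both ketal epimers converge) to give the planar peroxycarbenium ion 17, methoxide being lost in preference to the silylperoxy group because the silylated peroxide oxygen is the poorer donor towards tin. The unsubstituted CH2 terminus of 16 then attacks C5 in the Markovnikov sense, forming C4–C5 and the tertiary C3 cation 18. The silyl-bearing peroxy oxygen captures C3 and closes the 1,2-dioxolane, a five-membered SN1-type closure in which the oxygen lone pair reaches the empty p orbital of C3 through an envelope transition state, and the silyl group leaves the resulting oxonium ion for the tin-bound methoxide or chloride. The closest known reaction type is the Lewis acid-promoted (3+2) annulation of silyl peroxyketals with 1,1-disubstituted alkenes to 3,3,5,5-tetrasubstituted 1,2-dioxolanes. C5 is created in the C–C bond formation, where only the remote C7 centre distinguishes the two faces of 17, so no useful bias is expected; C3 is created in the ring closure relative to C5, and the required arrangement with the CH2CO2Me arm anti to the C6 chain is at best weakly preferred because each ring carbon carries a methyl and a primary alkyl group. The step depends on chemoselectivity: 16 is the only π-nucleophile present because the styryl diene is not yet installed, the ester cannot trap 18 (a four-membered ring would result), and the triisopropylsilyl ether and the saturated chain are inert at −78 °C. 16 is used in excess to outrun fragmentation of 17, and the (3S,5R) isomer 19 is separated by chromatography from the other three ring diastereomers.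

Step 12
Reactants: 19 methyl 2-[(3S,5R)-3,5-dimethyl-5-[(2R)-2-methyl-9-[tri(propan-2-yl)silyloxy]nonyl]-1,2-dioxolan-3-yl]acetate
Product: 20 methyl 2-[(3S,5R)-5-[(2R)-9-hydroxy-2-methylnonyl]-3,5-dimethyl-1,2-dioxolan-3-yl]acetate
Conditions: HF·pyridine, pyridine, THF, 0 °C → rt
Reagents that add atoms: none
Why: Fluoride cleavage of a primary triisopropylsilyl ether under buffered, weakly acidic conditions; the dialkyl peroxide and the methyl ester do not react, and basic fluoride sources that could open the β-peroxy ester are avoided.

Step 13
Reactants: 20 methyl 2-[(3S,5R)-5-[(2R)-9-hydroxy-2-methylnonyl]-3,5-dimethyl-1,2-dioxolan-3-yl]acetate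
Product: 21 methyl 2-[(3S,5R)-3,5-dimethyl-5-[(2R)-2-methyl-9-oxononyl]-1,2-dioxolan-3-yl]acetate
Conditions: Dess–Martin periodinane, CH2Cl2, 0 °C → rt
Reagents that add atoms: none
Why: Dess–Martin oxidation of a primary alcohol to the aldehyde under non-reducing, nearly neutral conditions that leave the O–O bond and the ester alone.

Step 14
Reactants: 21 methyl 2-[(3S,5R)-3,5-dimethyl-5-[(2R)-2-methyl-9-oxononyl]-1,2-dioxolan-3-yl]acetate; 22 diethyl [(2E)-3-phenylprop-2-en-1-yl]phosphonate (diethyl cinnamylphosphonate)
Product: 24 methyl 2-[(3S,5R)-3,5-dimethyl-5-[(2R,9E,11E)-2-methyl-12-phenyldodeca-9,11-dienyl]-1,2-dioxolan-3-yl]acetate, via lithiated phosphonate 23 (not isolated)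
Conditions: 22, n-BuLi, THF, −78 °C; then 21, −78 °C → rt
Reagents that add atoms: none
Why: Horner–Wadsworth–Emmons olefination with an allylic phosphonate carbanion, which should give the E alkene at C14=C15 while the C16=C17 geometry comes unchanged from 22. The carbanion is fully formed (phosphonate in slight excess over base) before the aldehyde is added, is less basic than an ester enolate, and adds to the aldehyde faster than it can deprotonate C2.

Step 15
Reactants: 24 methyl 2-[(3S,5R)-3,5-dimethyl-5-[(2R,9E,11E)-2-methyl-12-phenyldodeca-9,11-dienyl]-1,2-dioxolan-3-yl]acetate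
Product: 25 2-[(3S,5R)-3,5-dimethyl-5-[(2R,9E,11E)-2-methyl-12-phenyldodeca-9,11-dienyl]-1,2-dioxolan-3-yl]acetic acid
Conditions: LiOH, THF/MeOH/H2O, 0 °C → rt; then 1 M HCl to pH 3–4, 0 °C
Reagents that add atoms: lithium hydroxide, [Li+].[OH-]
Why: Saponification of a methyl ester with LiOH at or below room temperature, the usual last step for dioxolane-acetic esters. C3 and C5 carry no hydrogen, so base-induced Kornblum–DeLaMare cleavage is impossible, and brief, cold, mild acidification spares the diene.

## Compound list

1 | 4-bromobutan-1-ol | OCCCCBr | starting material
2 | (4-bromobutoxy)tri(propan-2-yl)silane | CC(C)[Si](OCCCCBr)(C(C)C)C(C)C | intermediate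
3 | triphenyl{4-[tri(propan-2-yl)silyloxy]butyl}phosphonium bromide | CC(C)[Si](OCCCC[P+](c1ccccc1)(c1ccccc1)c1ccccc1)(C(C)C)C(C)C.[Br-] | intermediate
4 | (R)-citronellal, (3R)-3,7-dimethyloct-6-enal | C[C@H](CCC=C(C)C)CC=O | starting material
5 | (4R)-4,8-dimethylnon-7-en-2-ol, both C2 epimers | C[C@H](CCC=C(C)C)CC(C)O | intermediate
6 | (4R)-4,8-dimethylnon-7-en-2-one | C[C@H](CCC=C(C)C)CC(C)=O | intermediate
7 | (4R)-6-(5,5-dimethyl-1,2,4-trioxolan-3-yl)-4-methylhexan-2-one, secondary ozonide | C[C@H](CCC1OOC(C)(C)O1)CC(C)=O | intermediate (not isolated)
8 | (4R)-4-methyl-6-oxoheptanal | C[C@H](CCC=O)CC(C)=O | intermediate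
9 | triphenyl{4-[tri(propan-2-yl)silyloxy]butylidene}phosphorane, ylide | CC(C)[Si](OCCCC=P(c1ccccc1)(c1ccccc1)c1ccccc1)(C(C)C)C(C)C | intermediate (not isolated)
10 | (4R,7Z)-4-methyl-11-[tri(propan-2-yl)silyloxy]undec-7-en-2-one | C[C@H](CC/C=C\CCCO[Si](C(C)C)(C(C)C)C(C)C)CC(C)=O | intermediate
11 | (4R)-4-methyl-11-[tri(propan-2-yl)silyloxy]undecan-2-one | C[C@H](CCCCCCCO[Si](C(C)C)(C(C)C)C(C)C)CC(C)=O | intermediate
12 | {[(8R)-8,10-dimethylundec-10-en-1-yl]oxy}tri(propan-2-yl)silane | C[C@H](CCCCCCCO[Si](C(C)C)(C(C)C)C(C)C)CC(C)=C | intermediate
13 | carbonyl oxide of ketone 11 (O-oxide at C5) | C[C@H](CCCCCCCO[Si](C(C)C)(C(C)C)C(C)C)CC(C)=[O+][O-] | intermediate (not isolated)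
14 | {[(8R)-10-hydroperoxy-10-methoxy-8-methylundecyl]oxy}tri(propan-2-yl)silane, both C10 epimers | C[C@H](CCCCCCCO[Si](C(C)C)(C(C)C)C(C)C)CC(C)(OC)OO | intermediate
15 | triethyl{[(4R)-2-methoxy-4-methyl-11-[tri(propan-2-yl)silyloxy]undecan-2-yl]peroxy}silane, both ketal epimers | C[C@H](CCCCCCCO[Si](C(C)C)(C(C)C)C(C)C)CC(C)(OC)OO[Si](CC)(CC)CC | intermediate
16 | methyl 3-methylbut-3-enoate | C=C(C)CC(=O)OC | starting material
17 | C5 peroxycarbenium ion (triethylsilylperoxy-substituted) | C[C@H](CCCCCCCO[Si](C(C)C)(C(C)C)C(C)C)CC(C)=[O+]O[Si](CC)(CC)CC | intermediate (not isolated)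
18 | tertiary C3 carbocation after C4–C5 bond formation | C[C@H](CCCCCCCO[Si](C(C)C)(C(C)C)C(C)C)CC(C)(C[C+](C)CC(=O)OC)OO[Si](CC)(CC)CC | intermediate (not isolated)
19 | methyl 2-[(3S,5R)-3,5-dimethyl-5-[(2R)-2-methyl-9-[tri(propan-2-yl)silyloxy]nonyl]-1,2-dioxolan-3-yl]acetate | C[C@H](CCCCCCCO[Si](C(C)C)(C(C)C)C(C)C)C[C@]1(C)C[C@@](C)(CC(=O)OC)OO1 | intermediate
20 | methyl 2-[(3S,5R)-5-[(2R)-9-hydroxy-2-methylnonyl]-3,5-dimethyl-1,2-dioxolan-3-yl]acetate | C[C@H](CCCCCCCO)C[C@]1(C)C[C@@](C)(CC(=O)OC)OO1 | intermediate
21 | methyl 2-[(3S,5R)-3,5-dimethyl-5-[(2R)-2-methyl-9-oxononyl]-1,2-dioxolan-3-yl]acetate | C[C@H](CCCCCCC=O)C[C@]1(C)C[C@@](C)(CC(=O)OC)OO1 | intermediate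
22 | diethyl [(2E)-3-phenylprop-2-en-1-yl]phosphonate (diethyl cinnamylphosphonate) | CCOP(=O)(OCC)C/C=C/c1ccccc1 | starting material
23 | lithiated diethyl cinnamylphosphonate | [Li+].CCOP(=O)(OCC)[CH-]/C=C/c1ccccc1 | intermediate (not isolated)
24 | methyl 2-[(3S,5R)-3,5-dimethyl-5-[(2R,9E,11E)-2-methyl-12-phenyldodeca-9,11-dienyl]-1,2-dioxolan-3-yl]acetate | C[C@H](CCCCCC/C=C/C=C/c1ccccc1)C[C@]1(C)C[C@@](C)(CC(=O)OC)OO1 | intermediate
25 | 2-[(3S,5R)-3,5-dimethyl-5-[(2R,9E,11E)-2-methyl-12-phenyldodeca-9,11-dienyl]-1,2-dioxolan-3-yl]acetic acid | C[C@H](CCCCCC/C=C/C=C/c1ccccc1)C[C@]1(C)C[C@@](C)(CC(=O)O)OO1 | target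

## Step count and least certain steps

Total: 15 steps. Longest linear sequence: 13 steps (steps 3–15, from 4 to 25); steps 1–2 form a two-step side branch.

**Step 11 (key step).**
- What may go wrong: sluggish attack of the ester-bearing alkene, whose nucleophilicity is lowered by the inductive effect of the ester and by SnCl4 binding to it. Fragmentation of the peroxycarbenium ion (C-to-O migration) or proton loss from the C3 cation could then compete. In addition, unselective attack on the two faces of the C5 cation and weak cis/trans discrimination in the ring closure would leave a demanding separation of four diastereomers.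
- Fallback (from 15 and 16, back to the route at 19): the single annulation is replaced by C–C bond formation followed by conjugate peroxide addition. 16 would be converted with LiN(iPr)2 and Me3SiCl into the silyl dienol ether 1-methoxy-3-methyl-1-(trimethylsilyloxy)buta-1,3-diene F1, a far stronger π-nucleophile. F1 would add through its γ-carbon to the peroxycarbenium ion from 15 (SnCl4, CH2Cl2, −78 °C, vinylogous Mukaiyama-type addition), forming the same C4–C5 bond and giving methyl (7R)-3,5,7-trimethyl-5-(triethylsilylperoxy)-14-[tri(propan-2-yl)silyloxy]tetradec-2-enoate F2. Buffered fluoride (Bu4NF/AcOH, THF, 0 °C) would free the hydroperoxide methyl (7R)-5-hydroperoxy-3,5,7-trimethyl-14-[tri(propan-2-yl)silyloxy]tetradec-2-enoate F3 without touching the primary silyl ether. Et2NH in CF3CH2OH would then close the ring by 5-exo-trig conjugate addition of the hydroperoxide to C3, giving 19 after the same diastereomer separation.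

**Step 14.**
- What may go wrong: incomplete E selectivity at C14=C15, and base-induced opening of the dioxolane by deprotonation at C2 followed by expulsion of the C3 peroxide oxygen.
- Fallback (from 21, back at 24): a Wittig reaction with the less basic, semi-stabilised ylide from cinnamyltriphenylphosphonium chloride and NaN(SiMe3)2 (THF, −78 °C → 0 °C) would give the diene as a C14=C15 mixture containing methyl 2-[(3S,5R)-3,5-dimethyl-5-[(2R,9Z,11E)-2-methyl-12-phenyldodeca-9,11-dienyl]-1,2-dioxolan-3-yl]acetate F8. Catalytic iodine in daylight would then equilibrate the mixture to the (E,E) diene 24.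

**Step 6.**
- What may go wrong: competing olefination or enolisation at the methyl ketone, and base-induced intramolecular aldol condensation of the 1,6-keto aldehyde under the ylide conditions.
- Fallback (from 5, back at 11): the ketone is not formed until the chain is complete. Ozonolysis of 5 (O3, CH2Cl2, −78 °C; Me2S) would give (4R)-6-hydroxy-4-methylheptanal F4. Wittig reaction with two equivalents of ylide 9 would give (4R,7Z)-4-methyl-11-[tri(propan-2-yl)silyloxy]undec-7-en-2-ol F5. Hydrogenation (H2, Pd/C) would give (4R)-4-methyl-11-[tri(propan-2-yl)silyloxy]undecan-2-ol F6, and Dess–Martin oxidation would deliver 11. The step count is unchanged.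

**Step 9.**
- What may go wrong: fragmentation of the primary ozonide in the unwanted sense (towards the ketone and formaldehyde O-oxide), and reversion of the hydroperoxy ketal to the ketone by loss of methanol and hydrogen peroxide during concentration or chromatography.
- Fallback (from 11, back at 14): ozone is avoided. 11 would be converted with HC(OMe)3 and catalytic TsOH in MeOH into the dimethyl ketal {[(8R)-10,10-dimethoxy-8-methylundecyl]oxy}tri(propan-2-yl)silane F7. Acid-catalysed exchange of one methoxy group with ethereal H2O2 at 0 °C would give 14. This variant uses concentrated hydrogen peroxide and is therefore kept as a reserve only.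

## Further compounds

F1 | step 11 | 1-methoxy-3-methyl-1-(trimethylsilyloxy)buta-1,3-diene | COC(O[Si](C)(C)C)=CC(C)=C
F2 | step 11 | methyl (7R)-3,5,7-trimethyl-5-(triethylsilylperoxy)-14-[tri(propan-2-yl)silyloxy]tetradec-2-enoate (C5 epimers, both alkene isomers) | C[C@H](CCCCCCCO[Si](C(C)C)(C(C)C)C(C)C)CC(C)(CC(C)=CC(=O)OC)OO[Si](CC)(CC)CC
F3 | step 11 | methyl (7R)-5-hydroperoxy-3,5,7-trimethyl-14-[tri(propan-2-yl)silyloxy]tetradec-2-enoate (C5 epimers, both alkene isomers) | C[C@H](CCCCCCCO[Si](C(C)C)(C(C)C)C(C)C)CC(C)(CC(C)=CC(=O)OC)OO
F4 | step 6 | (4R)-6-hydroxy-4-methylheptanal (both C6 epimers) | C[C@H](CCC=O)CC(C)O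
F5 | step 6 | (4R,7Z)-4-methyl-11-[tri(propan-2-yl)silyloxy]undec-7-en-2-ol (both C2 epimers) | C[C@H](CC/C=C\CCCO[Si](C(C)C)(C(C)C)C(C)C)CC(C)O
F6 | step 6 | (4R)-4-methyl-11-[tri(propan-2-yl)silyloxy]undecan-2-ol (both C2 epimers) | C[C@H](CCCCCCCO[Si](C(C)C)(C(C)C)C(C)C)CC(C)O
F7 | step 9 | {[(8R)-10,10-dimethoxy-8-methylundecyl]oxy}tri(propan-2-yl)silane | C[C@H](CCCCCCCO[Si](C(C)C)(C(C)C)C(C)C)CC(C)(OC)OC
F8 | step 14 | methyl 2-[(3S,5R)-3,5-dimethyl-5-[(2R,9Z,11E)-2-methyl-12-phenyldodeca-9,11-dienyl]-1,2-dioxolan-3-yl]acetate | C[C@H](CCCCCC/C=C\C=C\c1ccccc1)C[C@]1(C)C[C@@](C)(CC(=O)OC)OO1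
A1 | alternative 1 | (3S,5R)-3-ethenyl-3,5-dimethyl-5-[(2R)-2-methyl-9-[tri(propan-2-yl)silyloxy]nonyl]-1,2-dioxolane | C[C@H](CCCCCCCO[Si](C(C)C)(C(C)C)C(C)C)C[C@]1(C)C[C@@](C)(C=C)OO1
A2 | alternative 1 | 1-ethenyl-1,2-dimethyl-2-[(2R)-2-methyl-9-[tri(propan-2-yl)silyloxy]nonyl]cyclopropane (ring stereoisomers) | C[C@H](CCCCCCCO[Si](C(C)C)(C(C)C)C(C)C)CC1(C)CC1(C)C=C
A3 | alternative 2 | (3R,5R)-3,5-dimethyl-5-[(2R)-2-methyl-9-[tri(propan-2-yl)silyloxy]nonyl]-3-[2-(triethylsilyloxy)ethyl]-1,2-dioxolane | C[C@H](CCCCCCCO[Si](C(C)C)(C(C)C)C(C)C)C[C@]1(C)C[C@@](C)(CCO[Si](CC)(CC)CC)OO1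
A4 | alternative 2 | open-chain tertiary triethylsilyl peroxide at C3 with a C5 methylidene group, a 2-(triethylsilyloxy)ethyl arm and the silyl-protected chain (C3 and C7 as in the target) | C[C@H](CCCCCCCO[Si](C(C)C)(C(C)C)C(C)C)CC(=C)C[C@@](C)(CCO[Si](CC)(CC)CC)OO[Si](CC)(CC)CC
A5 | alternative 3 | 2-[(3R,5R)-3,5-dimethyl-5-[(2R)-2-methyl-9-[tri(propan-2-yl)silyloxy]nonyl]-1,2-dioxolan-3-yl]ethyl acetate | C[C@H](CCCCCCCO[Si](C(C)C)(C(C)C)C(C)C)C[C@]1(C)C[C@@](C)(CCOC(C)=O)OO1
A6 | alternative 3 | 3-methoxy-3-(triethylsilylperoxy)butyl acetate | CC(=O)OCCC(C)(OC)OO[Si](CC)(CC)CC
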